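**Retrosynthetic overview**
- Target ⇐ global desilylation ⇐ Suzuki attachment of the (E)‑3‑silyloxypropenyl chain to a 7‑bromo‑1,4‑benzodioxane.
- C3–CH2OH ⇐ C3–dioxolane by periodate excision and reduction; the carbon of the L‑glyceraldehyde stereocentre becomes the CH2OH carbon.
- The 1,4‑dioxane ring (the only ring formed) ⇐ inverse‑demand hetero‑Diels–Alder of 5‑bromo‑3‑methoxy‑o‑benzoquinone (O=C–C=O heterodiene) with an (E)‑styryl dioxolane; E geometry gives trans, the dioxolane stereocentre selects the face.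
- Dienophile ⇐ Heck coupling of silylated 4‑bromo‑2,6‑dimethoxyphenol with (R)‑4‑vinyl‑dioxolane, itself from (S)‑glyceraldehyde acetonide; quinone precursor ⇐ Dakin oxidation of 5‑bromo‑o‑vanillin.

Assumptions: the target is the trans‑(2S,3S) enantiomer, which is what the SMILES encodes. Ring numbering used throughout: O1–C2(aryl)–C3–O4–C4a–C5(OMe)…C7. Compounds 1, 3, 6 and 11 are taken as catalogue items. The face and regiochemistry of Step 5 are predictions from models, not from a direct precedent.

**Step 1**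
Reactants: 1, 4‑bromo‑2,6‑dimethoxyphenol
Product: 2, tert‑butyl(4‑bromo‑2,6‑dimethoxyphenoxy)dimethylsilane
Conditions: TBSCl, imidazole, DMF, rt→40 °C
Reagents that add atoms: TBSCl, CC(C)(C)[Si](C)(C)Cl
Why: Standard phenol silylation; the silyl ether masks the easily oxidised syringyl phenol so the styrene can later act only as a dienophile toward an o‑quinone.

**Step 2**
Reactants: 3, (S)‑2,2‑dimethyl‑1,3‑dioxolane‑4‑carbaldehyde (L‑glyceraldehyde acetonide, ex L‑ascorbic acid)
Product: 4, (4R)‑4‑ethenyl‑2,2‑dimethyl‑1,3‑dioxolane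
Conditions: Ph3PCH3Br, KHMDS, THF, −78 °C→rt; distil (volatile)
Reagents that add atoms: methyltriphenylphosphonium bromide, C[P+](c1ccccc1)(c1ccccc1)c1ccccc1.[Br-]
Why: Wittig methylenation with a non‑stabilised ylide at low temperature does not epimerise the α‑alkoxy aldehyde; the stereocentre is unchanged in space (descriptor S→R only by CIP priority change).

**Step 3**
Reactants: 2, aryl bromide; 4, (4R)‑4‑ethenyl‑2,2‑dimethyl‑1,3‑dioxolane (1.5 equiv)
Product: 5, tert‑butyl{4‑[(E)‑2‑[(4R)‑2,2‑dimethyl‑1,3‑dioxolan‑4‑yl]ethenyl]‑2,6‑dimethoxyphenoxy}dimethylsilane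
Conditions: Pd2(dba)3 (2.5 mol %), [(t‑Bu)3PH]BF4 (10 mol %), Cy2NMe, dioxane, 80 °C
Reagents that add atoms: none
Why: Mizoroki–Heck arylation of the terminal alkene gives the conjugated E‑styrene by syn insertion and syn β‑H elimination toward the benzylic hydrogen; the bulky phosphine/amine system traps Pd–H quickly, so the allylic stereocentre is not touched.

**Step 4**
Reactants: 6, 5‑bromo‑2‑hydroxy‑3‑methoxybenzaldehyde (5‑bromo‑o‑vanillin)
Product: 7, 5‑bromo‑3‑methoxybenzene‑1,2‑diol
Conditions: 30 % H2O2, aq NaOH, THF/H2O, 0 °C→rt; then HCl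
Reagents that add atoms: hydrogen peroxide, OO
Why: Dakin oxidation: aryl migration in the peroxide adduct of an o‑hydroxybenzaldehyde gives the formate, which hydrolyses in situ to the catechol.

**Step 5 (key ring formation)**
Reactants: 7, catechol (2 equiv, added slowly); 5, dienophile
Product: 8, (2S,3R)‑7‑bromo‑2‑[4‑(tert‑butyldimethylsilyloxy)‑3,5‑dimethoxyphenyl]‑3‑[(4S)‑2,2‑dimethyl‑1,3‑dioxolan‑4‑yl]‑5‑methoxy‑2,3‑dihydro‑1,4‑benzodioxine (2,3‑trans)
Conditions: Ag2O (3 equiv), 4 Å MS, PhMe, dark, rt→45 °C; chromatography to remove the minor diastereomer/regioisomer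
Reagents that add atoms: none (Ag2O only removes 2 H from 7)
Why: Ag2O generates 5‑bromo‑3‑methoxy‑o‑benzoquinone in situ, which adds to the styrene as a heterodiene in an inverse‑electron‑demand hetero‑Diels–Alder reaction, with three controlling elements:
- Relative configuration: suprafacial addition to the E‑alkene gives the 2,3‑trans ring.
- Regiochemistry: the nucleophilic non‑benzylic alkene carbon bonds to the oxygen of the carbonyl next to C–OMe (the carbonyl that is not a vinylogous ester), placing the aryl‑bearing carbon on O1.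
- Absolute configuration: attack anti (erythro) to the dioxolane C–O bond (inside‑alkoxy/Kishi model) sets C3, and with it C2. Expected selectivity is modest (about 3–5:1), but the minor face gives a separable diastereomer, so enantiopurity is not eroded.

**Step 6**
Reactants: 8, cycloadduct
Product: 10, (2S,3S)‑7‑bromo‑2‑[4‑(tert‑butyldimethylsilyloxy)‑3,5‑dimethoxyphenyl]‑3‑(hydroxymethyl)‑5‑methoxy‑2,3‑dihydro‑1,4‑benzodioxine, via the non‑isolated aldehyde 9, (2S,3R)‑…‑2,3‑dihydro‑1,4‑benzodioxine‑3‑carbaldehyde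
Conditions: H5IO6, EtOAc, 0 °C→rt; filter; then NaBH4, MeOH, 0 °C
Reagents that add atoms: none
Why: Periodic acid removes the terminal acetonide and cleaves the resulting glycol in one pot (Malaprade), and the α‑aryloxy aldehyde is reduced cold at once, so C3 is not epimerised (the trans isomer is in any case the thermodynamic one, and C2 is unaffected); the descriptor at C3 changes R→S only by priority.

**Step 7**
Reactants: 10, aryl bromide; 11, (E)‑tert‑butyldimethyl{[3‑(4,4,5,5‑tetramethyl‑1,3,2‑dioxaborolan‑2‑yl)prop‑2‑en‑1‑yl]oxy}silane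
Product: 12, (2S,3S)‑2‑[4‑(tert‑butyldimethylsilyloxy)‑3,5‑dimethoxyphenyl]‑7‑[(E)‑3‑(tert‑butyldimethylsilyloxy)prop‑1‑enyl]‑3‑(hydroxymethyl)‑5‑methoxy‑2,3‑dihydro‑1,4‑benzodioxine
Conditions: Pd(OAc)2/SPhos (5/10 mol %), K3PO4, THF/H2O, 60 °C
Reagents that add atoms: none
Why: Suzuki–Miyaura coupling transfers the alkenyl group with retention of E geometry; the electron‑rich ligand handles the oxygenated aryl bromide, and the free primary alcohol and both stereocentres are inert.

**Step 8**
Reactants: 12, bis‑silyl ether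
Product: 13, 4‑[(2S,3S)‑3‑(hydroxymethyl)‑7‑[(E)‑3‑hydroxyprop‑1‑enyl]‑5‑methoxy‑2,3‑dihydro‑1,4‑benzodioxin‑2‑yl]‑2,6‑dimethoxyphenol (target)
Conditions: TBAF, AcOH (buffer), THF, 0 °C→rt
Reagents that add atoms: none
Why: Fluoride cleaves the aryl and the primary allylic silyl ethers together; buffering avoids air oxidation of the syringyl phenoxide and leaves the benzylic aryl ether untouched.

**Compound list**
1 | 4‑bromo‑2,6‑dimethoxyphenol | COc1cc(Br)cc(OC)c1O | starting material
2 | tert‑butyl(4‑bromo‑2,6‑dimethoxyphenoxy)dimethylsilane | COc1cc(Br)cc(OC)c1O[Si](C)(C)C(C)(C)C | intermediate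
3 | (S)‑2,2‑dimethyl‑1,3‑dioxolane‑4‑carbaldehyde | O=C[C@@H]1COC(C)(C)O1 | starting material
4 | (4R)‑4‑ethenyl‑2,2‑dimethyl‑1,3‑dioxolane | C=C[C@@H]1COC(C)(C)O1 | intermediate
5 | (R,E)‑styryl dioxolane dienophile | COc1cc(/C=C/[C@@H]2COC(C)(C)O2)cc(OC)c1O[Si](C)(C)C(C)(C)C | intermediate
6 | 5‑bromo‑2‑hydroxy‑3‑methoxybenzaldehyde | COc1cc(Br)cc(C=O)c1O | starting material
7 | 5‑bromo‑3‑methoxybenzene‑1,2‑diol | COc1cc(Br)cc(O)c1O | intermediate
8 | (2S,3R,4′S) trans cycloadduct | COc1cc([C@@H]2Oc3cc(Br)cc(OC)c3O[C@H]2[C@@H]2COC(C)(C)O2)cc(OC)c1O[Si](C)(C)C(C)(C)C | intermediate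
9 | (2S,3R) trans 3‑carbaldehyde | COc1cc([C@@H]2Oc3cc(Br)cc(OC)c3O[C@H]2C=O)cc(OC)c1O[Si](C)(C)C(C)(C)C | intermediate (not isolated)
10 | (2S,3S) 7‑bromo 3‑hydroxymethyl benzodioxane | COc1cc([C@@H]2Oc3cc(Br)cc(OC)c3O[C@H]2CO)cc(OC)c1O[Si](C)(C)C(C)(C)C | intermediate
11 | (E)‑3‑(TBS‑oxy)prop‑1‑enylboronic acid pinacol ester | CC(C)(C)[Si](C)(C)OC/C=C/B1OC(C)(C)C(C)(C)O1 | starting material
12 | (2S,3S) bis‑TBS ether | COc1cc([C@@H]2Oc3cc(/C=C/CO[Si](C)(C)C(C)(C)C)cc(OC)c3O[C@H]2CO)cc(OC)c1O[Si](C)(C)C(C)(C)C | intermediate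
13 | target (CID11188887) | COc1cc([C@@H]2Oc3cc(/C=C/CO)cc(OC)c3O[C@H]2CO)cc(OC)c1O | target

**Step count**
Total: 8 steps; Step 6 is a telescoped cleavage/reduction with one isolation, so 9 if counted as two. Longest linear sequence: 6 steps (1→2→5→8→10→12→13).

**Steps most likely to fail, with fallbacks**
1. Step 5 (hetero‑Diels–Alder). The dienophile is only moderately electron‑rich, the quinone can decompose first, and the regio‑ and facial selectivities are predictions. Fallback: abandon the concerted cycloaddition. Desilylate 5 to the free p‑hydroxystyrene and couple it with 7 under Ag2CO3 (phenoxy‑radical β–O–4 coupling, then quinone‑methide closure to the trans ring). Separate diastereomers as before and re‑silylate before Step 6. If the facial preference proves to be the opposite, use the D‑mannitol‑derived enantiomer of 3.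
2. Step 3 (Heck). β‑H elimination toward the dioxolane C–H would give an enol ether, and 4 is volatile. Fallback: build the alkene by Horner–Wadsworth–Emmons olefination of aldehyde 3 with diethyl [4‑(TBS‑oxy)‑3,5‑dimethoxybenzyl]phosphonate, made from syringaldehyde by silylation, NaBH4 reduction and ZnI2/P(OEt)3. This gives the E‑alkene without Pd–H chemistry.
3. Step 7 (Suzuki on an electron‑rich aryl bromide; protodeboronation of the alkenyl boronate). Fallback: Heck coupling of 10 with ethyl acrylate, then DIBAL reduction of the cinnamate to the allylic alcohol (one extra step).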